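I began from a leftover: the part of the initiator that the impurity and the side path to spent initiator B leave over to begin chains.

free monomer 0.80 M; transfer agent 0.240 M; initiator 5 mol%; impurity 18 mM; time 1.0 h

    free monomer + initiator → living end + monomer in chains (k1 = 0.092 /M/s)
    free monomer + living end → monomer in chains + living end, rate k2*[living end]*[free monomer] (k2 = 0.066 /M/s)
    living end + transfer agent → dead chain (k3 = 0.0027 /M/s)
    initiator + impurity → spent initiator A (k4 = 2.3 /M/s)
    free monomer + initiator → spent initiator B (k5 = 0.0079 /M/s)
    free monomer → uncatalysed product (k6 = 0.0013 /s)

- the average divides the monomer in chains by the number of chains begun, living and dead together
- run time (flask): 1.0 h

1. average number of monomer units in a chain (chains begun, living or dead) at 1.0 h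
2. part of the free monomer that has reacted at 1.0 h

I turned the constants into half-lives at the charged amounts and set them in a column of four: initiator against impurity, 0.28 min; free monomer into first chains, with initiator held at its charge, 0.052 h; free monomer to uncatalysed product, 0.15 h; living end against transfer agent, 0.30 h. The first row is shorter than the others, so the initiator was shared out while [free monomer] stood near its charge, but [impurity] could not stand so, because the initiator charged, 0.0400 M, is more than the 18 mM of impurity. The starting rates of the initiator's three paths gave me 0.0243 M of chains begun, which I took as a low count, since they hold the impurity's share at its starting size while [impurity] falls. The second row assumes a held initiator, which the first row denies, so I set it aside. The last row is twice the third, so I let [living end] stand at that count while the free monomer went, and took what followed as a high figure, since the living ends do thin.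

Propagation and the uncatalysed loss are both first order in [free monomer], so their ratio holds as it falls. I kept it as the chain pull, 1.23, the rate at which living ends take free monomer over the rate at which it goes to uncatalysed product, a selectivity factor in the usual term. That pull sends 55.2 % of the free monomer into chains, so my average was 18.2. Because the third row is shorter than the hour, the uncatalysed loss by itself gave at least 99.1 % reacted.

The forecast gave 15.5, between 14 and 17, and 99.9 %, from about 0.027 M of chains where I had 0.0243 M: "Those living ends then decay slowly through transfer while propagation and the uncatalysed loss compete for monomer". My average stood above its range.

The flask gave an average of 15.6 and 99.9 % reacted, inside the forecast's range and below my figure. Its monomer in chains over uncatalysed product read 1.14 at 1.00 h against a pull of 1.23; in the neighbour charged with 0.32 M of free monomer the pull comes to 0.326 and the reading to 0.286. The first flask had not quite come to rest at that hour: by 10.0 h its [living end] had fallen from 0.00310 M to 2.49 × 10⁻¹¹ M and its [dead chain] had risen from 0.0240 M to 0.0271 M, while its average stayed 15.6.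

The numbers of this flask were chosen freely, and the outcome is calculated.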